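The candidate at the bench is handed these flasks and these readings.

| flask | substrate | partner | reagent | remark | time |
|---|---|---|---|---|---|
| violet | 0.40 M | 0.48 M | 0.44 M | run made earlier |  |
| green | 0.40 M | 0.48 M | 0.29 M | run made earlier |  |
| ochre | 0.40 M | 0.48 M | 0.66 M | run made earlier |  |
| north | 0.40 M (fed, over 1.25 h) | 0.480 M | 0.440 M | all but substrate at the start; substrate goes in evenly over 1.25 h, the run ends at 2.5 h | 2.5 h |
| east | 0.40 M | 0.480 M | 0.440 M (fed, over 1.25 h) | a stirred flask in which reagent is dosed at a steady rate over 1.25 h without added volume, worked up at 2.5 h | 2.5 h |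
| west | 0.40 M | 0.480 M | 0.440 M | everything together in a closed stirred flask, run for 2.5 h | 2.5 h |
| north-west | 0.40 M | 0.480 M | 0.440 M | one stirred flow tank at steady state, fed with the mixture as stated, mean residence time 2.5 h |  |

| run | time / h | target / % | over-reaction product / % | substrate / % |
|---|---|---|---|---|
| violet | 0.200 | 2.7 | 0 | 24.2 |
| violet | 0.333 | 0.6 | 0 | 14.6 |
| violet | 0.500 | 1.8 | 0.9 | 9.3 |
| violet | 0.667 | 2.8 | 0 | 5.8 |
| violet | 1.00 | 2.2 | 0 | 5.2 |
| violet | 1.50 | 3.4 | 0.6 | 3.1 |
| violet | 2.50 | 5.9 | 0 | 1.5 |
| green | 0.133 | 0.3 | 0 | 51.0 |
| green | 0.417 | 0 | 0.8 | 33.6 |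
| green | 0.667 | 0 | 0 | 30.9 |
| green | 1.00 | 2.9 | 0 | 28.4 |
| green | 1.50 | 0.3 | 1.1 | 29.2 |
| green | 2.00 | 1.0 | 1.0 | 31.0 |
| green | 2.50 | 2.1 | 1.1 | 29.8 |
| ochre | 0.133 | 0.2 | 0 | 13.6 |
| ochre | 0.417 | 0 | 2.5 | 2.6 |
| ochre | 0.667 | 2.4 | 0 | 1.0 |
| ochre | 1.00 | 5.3 | 0 | 0.8 |
| ochre | 1.50 | 7.2 | 1.8 | 1.0 |
| ochre | 2.00 | 10.2 | 5.6 | 0.4 |
| ochre | 2.50 | 15.3 | 4.1 | 0 |

(readings scatter by 1 percentage point)

- the stated concentrations are those of everything mixed, before any reaction; amounts are the same in each set-up
- the feed brings no volume worth counting
- the earlier runs were made in a closed, stirred flask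
- a reading or a percentage of target counts all its forms, free or not

1. the set-up with the highest share of target in all that became target or over-reaction product, at the outlet or at the end ("none" if the first two lie within 2 percentage points) (north / east / west / north-west / none)
2. share of target in all that became target or over-reaction product, at the outlet or at the end, north
3. share of target in all that became target or over-reaction product, at the outlet or at the end, east
4. share of target in all that became target or over-reaction product, at the outlet or at the end, west
5. share of target in all that became target or over-reaction product, at the outlet or at the end, north-west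

*Where does the substrate go first?* To reagent, one to one: green should keep 27.5% of its substrate, and it reads 29.8%.

*And the share?* At the end of ochre over-reaction product reads less than target, so I reckon it as a correction to target. Suppose a steady fraction of the target is lost each hour. Then the loss rate, over-reaction product at the end divided by the area under the target curve, a pseudo-first-order constant, is 0.265 h⁻¹, read from ochre, whose target climbs higher than in the other runs. The share is then one over one plus that rate times the mean age of the target.

*Isn't that reading weak?* Yes: 4.1%, give or take 1 percentage point.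

*Ages, then?* If target forms evenly, west's mean age is half the time, so its share is 75.1%. In north reagent waits from the start, so I give it the same age and 75.1%. In the north-west tank the mean age is the residence time, which gives 60.1%.

*East?* In east the reagent dosed so far equals the substrate charge at 1.14 h. I let target start there, so east's share is 84.7%, my highest.

The forecast says otherwise: north 86%, east 78%, west 90%, north-west 82%, and “West is tentatively best”.

The simulation gives north 78.6%, east 85.3%, west 77.6%, north-west 64.9%; the best is east.

    reagent + partner → second intermediate (k = 0.578 M⁻¹ h⁻¹)
    partner + target ⇌ idle adduct, settled at all times (K = 9.32 M⁻¹)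
    open intermediate + second intermediate → target (k = 1.93 M⁻¹ h⁻¹)
    target → over-reaction product (k = 1.08 h⁻¹)
    substrate + reagent → open intermediate (k = 33.4 M⁻¹ h⁻¹)

Over-reaction product divided by target, then by the loss rate, gives a mean age of 0.651 h in east at the end, against 1.09 h in west. Now leave east until 6.0 h. The same reckoning, with target starting at 1.14 h, gives a mean age of 2.43 h and a share of 60.8%. That flask holds target 4.61% and over-reaction product 3.98%, a share of 53.7%.

The readings were generated by integration with constants of no real substance; scatter was added.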